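**Retrosynthetic overview**
- Disconnect the methine–ring A bond: a catalytic asymmetric Friedel–Crafts addition of ring A monomer 11 to a ring B ortho-quinone methide (o-QM), released in situ from sulfone 5, forms the target directly in the last step.
- Sulfone 5 comes from 3-prenylphloracetophenone 3, isovaleraldehyde and p-toluenesulfinic acid; 3 comes from phloracetophenone by enzymatic C-prenylation (aromatic prenyltransferase).
- Monomer 11 comes from 2',4'-dihydroxy-6'-methoxyacetophenone by 4-O-MOM protection, O-prenylation, para-Claisen–Cope rearrangement and deprotection.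
- No ring is constructed: both benzene rings are bought intact. Order of events: functionalise ring B, functionalise ring A, then join them at the stereocentre.

Assumption 1: the target stereocentre is (R) by CIP (OMe-ring > trihydroxy-ring > CH2 > H).
Assumption 2: the sense of induction in Step 7 must be found empirically. The catalyst pseudo-enantiomer that gives (R)-12 is meant.
Assumption 3: 2',4'-dihydroxy-6'-methoxyacetophenone and DMAPP (ammonium salt) are purchased.

**Step 1**
Reactants: 1, 2',4',6'-trihydroxyacetophenone (phloracetophenone); 2, dimethylallyl diphosphate (DMAPP)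
Product: 3, 1-[2,4,6-trihydroxy-3-(3-methylbut-2-en-1-yl)phenyl]ethanone
Conditions: recombinant DMATS-type aromatic prenyltransferase (e.g. AnaPT), 2 (1.3 equiv), Tris·HCl pH 7.5, CaCl2 5 mM, 5% DMSO, 37 °C, 16 h; EtOAc extraction
Reagents that add atoms: none (the prenyl unit comes from reactant 2)
Why: Enzymatic Friedel–Crafts C-prenylation; the enzyme delivers the dimethylallyl cation to a ring carbon of the symmetric acylphloroglucinol and gives mono-C-prenylation only, avoiding the O-prenyl and poly-prenyl mixtures of prenyl bromide/base.

**Step 2**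
Reactants: 3; 4, 3-methylbutanal (isovaleraldehyde)
Product: 5, (±)-1-{2,4,6-trihydroxy-3-(3-methylbut-2-en-1-yl)-5-[3-methyl-1-(4-methylbenzenesulfonyl)butyl]phenyl}ethanone
Conditions: p-TolSO2H (2 equiv, from TolSO2Na/HCl), 4 (1.5 equiv), EtOAc, 0 °C to rt; 3 added slowly; triturate
Reagents that add atoms: p-toluenesulfinic acid, Cc1ccc(cc1)S(=O)O
Why: Three-component Friedel–Crafts hydroxyalkylation with sulfinate trapping; the only free ring carbon of 3 adds to the aldehyde and the excess sulfinate captures the resulting o-QM in preference to a second molecule of 3, giving a bench-stable o-QM precursor whose racemic sulfone carbon is erased in Step 7.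

**Step 3**
Reactants: 6, 1-(2,4-dihydroxy-6-methoxyphenyl)ethanone
Product: 7, 1-[2-hydroxy-6-methoxy-4-(methoxymethoxy)phenyl]ethanone
Conditions: MOMCl (1.1 equiv), i-Pr2NEt, CH2Cl2, 0 °C
Reagents that add atoms: chloromethyl methyl ether, COCCl
Why: Selective O-alkylation (acetal protection); the 4-OH is free and more acidic, whereas the 2-OH is chelated to the acetyl carbonyl and stays untouched.

**Step 4**
Reactants: 7; 8, 3-methylbut-2-en-1-ol (prenol)
Product: 9, 1-[2-methoxy-4-(methoxymethoxy)-6-(3-methylbut-2-en-1-yloxy)phenyl]ethanone
Conditions: PPh3, DIAD, THF, 0 °C to rt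
Reagents that add atoms: none
Why: Mitsunobu etherification; it O-alkylates the chelated phenol under neutral conditions without competing C-alkylation, as used on the closely related bis-MOM phloracetophenone.

**Step 5**
Reactants: 9
Product: 10, 1-[6-hydroxy-2-methoxy-4-(methoxymethoxy)-3-(3-methylbut-2-en-1-yl)phenyl]ethanone
Conditions: PhNEt2, 200 °C, 3 h, Ar
Reagents that add atoms: none
Why: Para-Claisen–Cope rearrangement; the ortho-dienone (reverse-prenyl) relays by Cope shift to the position para to the ether oxygen, which is the carbon between OMe and OMOM, so the prenyl group lands exactly where ring A needs it.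

**Step 6**
Reactants: 10
Product: 11, 1-[4,6-dihydroxy-2-methoxy-3-(3-methylbut-2-en-1-yl)phenyl]ethanone
Conditions: 3 M HCl, MeOH, rt; NaHCO3 quench
Reagents that add atoms: none
Why: Acid-catalysed acetal (MOM) hydrolysis; at room temperature it is mild enough to leave the prenyl alkene uncyclised, as in prenylchalcone syntheses.

**Step 7**
Reactants: 5 (1.2 equiv); 11 (1.0 equiv)
Product: 12, 1-{3-[(1R)-1-[3-acetyl-2,4,6-trihydroxy-5-(3-methylbut-2-en-1-yl)phenyl]-3-methylbutyl]-2,4-dihydroxy-6-methoxy-5-(3-methylbut-2-en-1-yl)phenyl}ethanone (target)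
Conditions: quinine- or quinidine-derived 3,5-(CF3)2C6H3-squaramide (10 mol %; pseudo-enantiomer chosen for the (R) product), sat. aq. NaHCO3/CH2Cl2, 0 °C; pH 6 buffer quench; recrystallise to upgrade ee; keep product neutral and cold
Reagents that add atoms: none
Why: Catalytic asymmetric Friedel–Crafts (vinylogous Michael) alkylation of an in situ o-QM; bicarbonate-induced 1,4-elimination of sulfinate from 5 gives the planar ring B o-QM, and the bifunctional squaramide H-bonds to it while its quinuclidine positions the phenol of 11, so the single free carbon of 11 attacks one enantioface and rearomatisation sets the (R) centre. Ring B of 5 has no free carbon and 11 has no leaving group, so only the cross-product can form.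

**Compound list**
1 | 2',4',6'-trihydroxyacetophenone | CC(=O)c1c(O)cc(O)cc1O | starting material
2 | dimethylallyl diphosphate (DMAPP) | CC(C)=CCOP(=O)(O)OP(=O)(O)O | starting material
3 | 1-[2,4,6-trihydroxy-3-(3-methylbut-2-en-1-yl)phenyl]ethanone | CC(=O)c1c(O)cc(O)c(CC=C(C)C)c1O | intermediate
4 | 3-methylbutanal | CC(C)CC=O | starting material
5 | (±)-1-{2,4,6-trihydroxy-3-prenyl-5-[3-methyl-1-tosylbutyl]phenyl}ethanone | CC(=O)c1c(O)c(CC=C(C)C)c(O)c(C(CC(C)C)S(=O)(=O)c2ccc(C)cc2)c1O | intermediate
6 | 1-(2,4-dihydroxy-6-methoxyphenyl)ethanone | COc1cc(O)cc(O)c1C(C)=O | starting material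
7 | 1-[2-hydroxy-6-methoxy-4-(methoxymethoxy)phenyl]ethanone | COCOc1cc(O)c(C(C)=O)c(OC)c1 | intermediate
8 | 3-methylbut-2-en-1-ol | CC(C)=CCO | starting material
9 | 1-[2-methoxy-4-(methoxymethoxy)-6-(3-methylbut-2-en-1-yloxy)phenyl]ethanone | COCOc1cc(OCC=C(C)C)c(C(C)=O)c(OC)c1 | intermediate
10 | 1-[6-hydroxy-2-methoxy-4-(methoxymethoxy)-3-(3-methylbut-2-en-1-yl)phenyl]ethanone | COCOc1cc(O)c(C(C)=O)c(OC)c1CC=C(C)C | intermediate
11 | 1-[4,6-dihydroxy-2-methoxy-3-(3-methylbut-2-en-1-yl)phenyl]ethanone | COc1c(CC=C(C)C)c(O)cc(O)c1C(C)=O | intermediate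
12 | (R)-configured target, CID44559660 | COc1c(CC=C(C)C)c(O)c([C@H](CC(C)C)c2c(O)c(CC=C(C)C)c(O)c(C(C)=O)c2O)c(O)c1C(C)=O | target

**Totals**
Total steps: 7 (convergent). Longest linear sequence: 5 steps (6 → 7 → 9 → 10 → 11 → 12).

**Steps most likely to fail**
1. Step 7. Risks: modest ee with two polyphenolic partners, or erosion of ee by reversible retro-Friedel–Crafts under base. Fallback: move to a Brønsted-acid manifold. Convert 5 (Et3N, elimination then tautomerisation) into the achiral (E)-o-hydroxystyrene, 1-[2,4,6-trihydroxy-3-(3-methylbut-1-enyl)-5-prenylphenyl]ethanone. A chiral phosphoric acid (TRIP type, toluene, −40 °C) then protonates it to an ion-paired o-QM that 11 attacks, with no base present.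
2. Step 2. Risks: the symmetric bis-adduct (two molecules of 3 on one aldehyde) or acid-induced prenyl cyclisation. Fallback: make the o-QM precursor as a Betti (Mannich) base instead, from 3 and the preformed iminium of isovaleraldehyde and morpholine in EtOH without acid. The amine out-competes 3 for the o-QM; the o-QM is then released by N-methylation and mild base.
3. Step 5. Risks: ortho-Claisen (reverse-prenyl) by-product and thermal loss, giving a low yield of 10. Fallback: abandon prenyl migration and make 11 from the enzyme-derived 3 by regioselective O-methylation. This means bis-MOM protection of the 4-OH and the less hindered 6-OH, Me2SO4/K2CO3 methylation of the remaining 2-OH, then HCl/MeOH, with chromatographic removal of the minor regioisomer.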